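**Assumption:** the target is the trans-(2S,3S) dihydrobenzofuran exactly as drawn in the SMILES. The radical step gives the trans racemate, and the single enantiomer is obtained by preparative chiral HPLC at the protected stage.

## Retrosynthetic overview
- Target ⇐ removal of five MOM groups from the single-enantiomer protected trans-2,3-diaryl-dihydrobenzofuran **14**, which comes from racemate **13** by chiral HPLC.
- **13** ⇐ Heck reaction of the C6 bromide **12** with the protected vinylguaiacol **10**.
- **12** is built in one radical-polar-crossover step. The 2,6-bis(MOMO)aryl radical from iodide **5** adds to the ArA-bearing carbon of stilbene **11**. The resulting benzylic radical is oxidised to a cation and closed by the ortho oxygen, forming C3–C3a and C2–O together with the trans stereochemistry.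
- **11** ⇐ Heck reaction of **4** with **10**. Building blocks **4** and **5** come from resorcinol by Ir-catalysed C–H borylation and ortho-lithiation. **10** comes from catechol via guaiacol. The dihydrobenzofuran ring forms in the radical step, and the arene rings pre-exist.

## Route

**Step 1**
Reactants: 1, resorcinol
Product: 2, 1,3-bis(methoxymethoxy)benzene
Conditions: NaH, MOMCl, THF, 0 °C → rt
Reagents that add atoms: MOMCl, COCCl
Why: double O-alkylation protects both phenols as MOM ethers. MOM is chosen because it directs lithiation, survives the radical chemistry, and can be lost as MOM⁺ in the cyclisation.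

**Step 2**
Reactants: 2
Product: 3, 2-[3,5-bis(methoxymethoxy)phenyl]-4,4,5,5-tetramethyl-1,3,2-dioxaborolane
Conditions: B2pin2 (0.55 equiv), [Ir(cod)OMe]2 (1.5 mol %), dtbpy (3 mol %), THF, 80 °C
Reagents that add atoms: B2pin2, CC1(C)OB(OC1(C)C)B1OC(C)(C)C(C)(C)O1
Why: Ir-catalysed C–H borylation is sterically controlled and occurs only at C5, the position meta to both OMOM groups.

**Step 3**
Reactants: 3
Product: 4, 1-bromo-3,5-bis(methoxymethoxy)benzene
Conditions: CuBr2 (3 equiv), MeOH/H2O 1:1, 80 °C, sealed tube
Reagents that add atoms: CuBr2, [Cu+2].[Br-].[Br-]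
Why: Cu(II)-mediated bromodeboronation (halodeboronation) of the aryl pinacol boronate converts the C–B bond to C–Br.

**Step 4**
Reactants: 4
Product: 5, 5-bromo-2-iodo-1,3-bis(methoxymethoxy)benzene
Conditions: LiTMP, THF, −78 °C, 1 h; then I2, −78 °C → rt
Reagents that add atoms: I2, II
Why: directed ortho-metalation at C2, the position between the two OMOM groups, is doubly activated. LiTMP is used so that bromine–lithium exchange is avoided, and I2 traps the aryl lithium.

**Step 5**
Reactants: 6, catechol
Product: 7, guaiacol (2-methoxyphenol)
Conditions: MeI (1.0 equiv), K2CO3, acetone, 50 °C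
Reagents that add atoms: MeI, CI
Why: statistical mono-O-methylation, with guaiacol separated from veratrole and unreacted catechol.

**Step 6**
Reactants: 7
Product: 8, 4-bromo-2-methoxyphenol
Conditions: NBS, CH2Cl2, −20 °C → rt
Reagents that add atoms: NBS, O=C1CCC(=O)N1Br
Why: electrophilic bromination goes para to the strongly activating OH.

**Step 7**
Reactants: 8
Product: 9, 4-bromo-2-methoxy-1-(methoxymethoxy)benzene
Conditions: MOMCl, i-Pr2NEt, CH2Cl2, 0 °C → rt
Reagents that add atoms: MOMCl, COCCl
Why: O-alkylation protects the phenol so that it does not quench aryl radicals by hydrogen-atom transfer in the later radical step.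

**Step 8**
Reactants: 9
Product: 10, 2-methoxy-1-(methoxymethoxy)-4-vinylbenzene
Conditions: CH2=CHBF3K (1.3 equiv), PdCl2(dppf) (3 mol %), Cs2CO3, THF/H2O 9:1, 80 °C
Reagents that add atoms: potassium vinyltrifluoroborate, C=C[B-](F)(F)F.[K+]
Why: Suzuki–Miyaura vinylation of the aryl bromide.

**Step 9**
Reactants: 4, aryl bromide; 10, styrene (1.3 equiv)
Product: 11, (E)-1-[3,5-bis(MOMO)phenyl]-2-[3-methoxy-4-(MOMO)phenyl]ethene
Conditions: Pd(OAc)2 (3 mol %), P(o-tol)3 (6 mol %), Et3N, DMF, 100 °C
Reagents that add atoms: none
Why: Mizoroki–Heck coupling, which gives the (E)-stilbene selectively by syn-carbopalladation and β-H elimination.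

**Step 10**
Reactants: 5, aryl iodide; 11, stilbene (2 equiv)
Product: 12, rac-(2S,3S)-6-bromo-4-(MOMO)-2-[3-methoxy-4-(MOMO)phenyl]-3-[3,5-bis(MOMO)phenyl]-2,3-dihydrobenzofuran (trans; SMILES drawn as one enantiomer)
Conditions: fac-Ir(ppy)3 (2 mol %), 2,6-di-tert-butylpyridine (1.5 equiv), MeCN/HFIP 4:1, blue LEDs (450 nm), rt, 24 h
Reagents that add atoms: none (the byproduct is MOM–I)
Why: Meerwein-type aryl-radical addition followed by radical-polar-crossover oxy-cyclisation. The aryl radical adds to the stilbene carbon bearing the less donating 3,5-dialkoxyphenyl ring (ArA), because that gives the more stabilised benzylic radical next to the p-alkoxyaryl ring (ArB). Ir(IV) oxidises this radical to the p-alkoxybenzylic cation, and the ortho-OMOM oxygen closes the five-membered ring with loss of MOM⁺. C3 is formed racemically, and the ortho oxygen attacks anti to the C3 aryl group, so the trans isomer is formed. Proposed new method: the mechanism is Ir(III)* reduction of the electron-rich ArI to the aryl radical, radical addition to the alkene, oxidation of the benzylic radical by Ir(IV) in HFIP, and intramolecular O-trapping with loss of MOM⁺; the closest known reactions are photoredox Meerwein arylation–cyclisation of aryl diazoniums with tethered nucleophiles and Larock heteroannulation of 2-iodophenols with alkenes. The aryl bromide survives because ArI is reduced much more readily than ArBr.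

**Step 11**
Reactants: 12, aryl bromide; 10, styrene (2 equiv)
Product: 13, rac-(2S,3S)-pentakis-MOM-protected bisisorhapontigenin B (racemic, trans)
Conditions: Pd(OAc)2 (5 mol %), P(o-tol)3 (10 mol %), Et3N, DMF, 105 °C
Reagents that add atoms: none
Why: Mizoroki–Heck reaction installs the (E)-styryl group at C6; the C2 and C3 stereocentres are not touched.

**Step 12**
Reactants: 13
Product: 14, (2S,3S)-pentakis-MOM-protected bisisorhapontigenin B
Conditions: preparative chiral-phase HPLC (Chiralpak IA, n-hexane/i-PrOH), collecting the (2S,3S) enantiomer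
Reagents that add atoms: none
Why: resolution of the trans racemate fixes the absolute configuration, which is assigned by comparing [α]D and ECD with the natural product.

**Step 13**
Reactants: 14
Product: 15, bisisorhapontigenin B
Conditions: ZnBr2 (6 equiv), n-PrSH (12 equiv), CH2Cl2, 0 °C → rt, dark
Reagents that add atoms: none
Why: Lewis acid/thiol cleavage of all five MOM acetals is mild, which avoids acid-mediated benzylic ring-opening and racemisation at C2 as well as stilbene isomerisation.

## Compound list
1 | resorcinol | Oc1cccc(O)c1 | starting material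
2 | 1,3-bis(methoxymethoxy)benzene | COCOc1cccc(OCOC)c1 | intermediate
3 | 3,5-bis(MOMO)phenyl-Bpin | COCOc1cc(OCOC)cc(B2OC(C)(C)C(C)(C)O2)c1 | intermediate
4 | 1-bromo-3,5-bis(MOMO)benzene | COCOc1cc(Br)cc(OCOC)c1 | intermediate
5 | 5-bromo-2-iodo-1,3-bis(MOMO)benzene | COCOc1cc(Br)cc(OCOC)c1I | intermediate
6 | catechol | Oc1ccccc1O | starting material
7 | guaiacol | COc1ccccc1O | intermediate
8 | 4-bromo-2-methoxyphenol | COc1cc(Br)ccc1O | intermediate
9 | 4-bromo-2-methoxy-1-(MOMO)benzene | COCOc1ccc(Br)cc1OC | intermediate
10 | 2-methoxy-1-(MOMO)-4-vinylbenzene | C=Cc1ccc(OCOC)c(OC)c1 | intermediate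
11 | (E)-stilbene bearing 3,5-bis(MOMO)phenyl and 3-methoxy-4-(MOMO)phenyl | COCOc1cc(/C=C/c2ccc(OCOC)c(OC)c2)cc(OCOC)c1 | intermediate
12 | rac-trans-6-bromo-2,3-diaryl-4-MOMO-dihydrobenzofuran | Brc2cc(OCOC)c3c(c2)O[C@H](c2ccc(OCOC)c(OC)c2)[C@H]3c2cc(OCOC)cc(OCOC)c2 | intermediate (racemate; one enantiomer drawn)
13 | rac-pentakis-MOM bisisorhapontigenin B | COc1cc(/C=C/c2cc(OCOC)c3c(c2)O[C@H](c2ccc(OCOC)c(OC)c2)[C@H]3c2cc(OCOC)cc(OCOC)c2)ccc1OCOC | intermediate (racemate; one enantiomer drawn)
14 | (2S,3S)-pentakis-MOM bisisorhapontigenin B | COc1cc(/C=C/c2cc(OCOC)c3c(c2)O[C@H](c2ccc(OCOC)c(OC)c2)[C@H]3c2cc(OCOC)cc(OCOC)c2)ccc1OCOC | intermediate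
15 | bisisorhapontigenin B | COc1cc(/C=C/c2cc(O)c3c(c2)O[C@H](c2ccc(O)c(OC)c2)[C@H]3c2cc(O)cc(O)c2)ccc1O | target

**Total steps:** 13.
**Longest linear sequence:** 9 (catechol → 7 → 8 → 9 → 10 → 11 → 12 → 13/14 → 15, counting steps 5–13).

**Three steps most likely to fail**
1. **Step 10 (radical annulation).** Electron-rich ArI is hard to reduce, the aryl radical may take hydrogen from the MOM groups, the addition regiochemistry may be poor, and the cation may eliminate instead of closing.
   - Fallback: build a 2-aryl-4-OMOM-6-bromobenzofuran by Sonogashira coupling/5-endo cyclisation of a 2-iodophenol with the protected arylacetylene. Then add the 3,5-bis(MOMO)aryl radical (from ArI by halogen-atom transfer) to C3, and quench the C2 radical by H-atom transfer to give the trans product.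
2. **Step 4 (C2 lithiation of 4).** Deprotonation could occur at C4, next to Br, and lead to benzyne-type decomposition.
   - Fallback: iodinate first (n-BuLi, I2 on 2), then do the Ir borylation and CuBr2 bromodeboronation, which gives 5 by a different order of events.
3. **Step 12 (resolution).** The flexible pentakis-MOM compound may separate poorly on a chiral phase.
   - Fallback: set the stereochemistry by catalysis. Make the 2,3-diaryl benzofuran, hydrogenate it with a chiral Ru–NHC catalyst to the cis-dihydrobenzofuran, then epimerise C3 to trans with base.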